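(The runs were computed with made-up constants; scatter was added.)

The meeting took up one question: how much of what forms is ring, at the end of each flask from ash to maple.

the same everywhere: substrate 0.18 M

| flask | activator | capture agent | remark | time |
|---|---|---|---|---|
| Sunday's | 0.024 M | 3.6 mM | run made earlier |  |
| Saturday's | 0.37 M | 3.6 mM | run made earlier |  |
| ash | 0.0300 M | 3.60 mM |  | 8.0 h |
| elm | 0.0600 M | 3.60 mM |  | 8.0 h |
| alder | 0.120 M | 3.60 mM |  | 8.0 h |
| oak | 0.250 M | 3.60 mM |  | 8.0 h |
| maple | 0.500 M | 3.60 mM |  | 8.0 h |

| run | time / h | ring / % | open dimer / % |
|---|---|---|---|
| Sunday's | 0.333 | 1.3 | 6.3 |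
| Sunday's | 0.500 | 4.3 | 10.8 |
| Sunday's | 0.667 | 6.0 | 12.3 |
| Sunday's | 1.00 | 4.5 | 11.3 |
| Sunday's | 1.50 | 4.5 | 13.1 |
| Sunday's | 2.50 | 4.5 | 12.8 |
| Sunday's | 4.00 | 4.2 | 11.5 |
| Saturday's | 0.200 | 31.3 | 29.5 |
| Saturday's | 0.667 | 46.2 | 38.2 |
| Saturday's | 1.00 | 43.8 | 38.7 |
| Saturday's | 1.50 | 39.3 | 39.5 |
| Saturday's | 2.50 | 30.4 | 38.1 |
| Saturday's | 3.00 | 28.6 | 39.5 |
| Saturday's | 4.00 | 24.3 | 37.8 |

(readings scatter by 1 percentage point)

- a species is counted by the substrate in it: one open dimer counts as two
- on the list of suspects stand: activated form -> ring; ring <-> isomer of the product; substrate + activator -> activated form; activator + ring -> over-reaction product; substrate + activated form -> open dimer; capture agent + activated form -> trapped intermediate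
- "hardly changes" means that all values lie within two and a half points (for a concentration: within two and a half percent of the largest)

- share of ring in all that became ring or open dimer or isomer of the product or trapped intermediate or over-reaction product for ash, elm, alder, oak, maple, in this order
- how the row runs (hardly changes / falls all the way / rises, then falls / falls, then rises / rises all the way)

The chair proposed counting turnovers. One turnover uses one activator and makes one activated form, which can become ring or trapped intermediate, or take a second substrate and become open dimer. She noted that Sunday's charge of activator was 13.3% of the substrate charged, and she counted that charge as fully turned over, since the open dimer readings stand level from 1.00 h on.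

A colleague then averaged Sunday's readings from that time on. Ring stood at 4.43%, and open dimer, at two substrates per turnover, accounted for 6.09%. That left 2.82% unaccounted for, which he put at 21.2% of the turnovers. The meeting named this the unseen share: the part of the turnovers that stands in neither ring nor open dimer.

A third member pointed out that Sunday's gap is larger than the capture agent's whole charge of 2.00%, though with readings good to one point the margin is narrow. She suspected the isomer of the product. Because ash's activator charge is less than its substrate charge, activator is the limiting reagent there. My own reckoning therefore gave ash 3.53% of the substrate charged as unseen.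

The forecast gave 23%, 29%, 41%, 27% and 6%, a row that rises, then falls, and held that “The ring then stays flat once the activator is gone, so isomerisation is minor”. My count does not part from it on Sunday's readings, which show the gap but not how it divides: taking the capture agent's whole charge from the gap leaves 0.82 percentage points, beside the forecast's about 1 point.

The row came out at 16.2%, 18.0%, 22.9%, 23.3% and 19.1%; it rises, then falls.

    activated form → ring (k = 10.0 h⁻¹)
    ring ⇌ isomer of the product (K = 1.20, k = 0.400 h⁻¹)
    substrate + activator → activated form (k = 18.0 L mol⁻¹ h⁻¹)
    activator + ring → over-reaction product (k = 0.260 L mol⁻¹ h⁻¹)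
    substrate + activated form → open dimer (k = 58.0 L mol⁻¹ h⁻¹)
    capture agent + activated form → trapped intermediate (k = 33.0 L mol⁻¹ h⁻¹)

In ash, with activator at 0%, ring stands at 3.97% beside isomer of the product at 4.73%, and trapped intermediate at 0.101%. The unseen part there is 4.85% of the substrate charged, more than the 3.53% reckoned. In elm, with activator also at 0%, the unseen share gives 7.05%, and isomer of the product stands higher, at 10.2%.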